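4 questions wait on this bench, 2 for each flask, and I hand over both flasks, east and north-east, still running.

| flask | starting material | coupling partner | protic impurity | time |
|---|---|---|---|---|
| east | 0.016 M | 0.0192 M | 1.60 mM | 15 h |
| north-east | 0.016 M | 0.0192 M | 3.20 mM | 15 h |

    starting material + coupling partner → intermediate A (k1 = 0.0249 M⁻¹ s⁻¹)
    intermediate A ⇌ intermediate B (K2 = 1.4, k2 = 2.43 × 10⁻⁴ s⁻¹)
    coupling partner + intermediate B ⇌ product (K3 = 30.6 M⁻¹, k3 = 0.0384 M⁻¹ s⁻¹)
    starting material + protic impurity → quenched substrate (k4 = 1.89 M⁻¹ s⁻¹)

- which of these there is most of at the end, counted by the starting material in it, east (starting material / intermediate A / intermediate B / product)
- which of these there is most of at the end, counted by the starting material in it, north-east (starting material / intermediate A / intermediate B / product)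
- the largest of these amounts at the end, in percent of the starting material charged, east
- the largest of these amounts at the end, in percent of the starting material charged, north-east

Here is what is in them. In east, starting material, the limiting reagent, has a half-life of 0.064 h by the step with protic impurity and 0.40 h by the coupling step, each reckoned with the charges held as they stand, so I write off the whole charge of protic impurity, there and in north-east. Each surviving starting material then takes one coupling partner, so the spare partner, before product takes its own share, is the charged [coupling partner] minus (the charged [starting material] minus the charged [protic impurity]): 4.80 mM in east and 6.40 mM in north-east. I call that spare times the equilibrium constant 30.6 M⁻¹ the pull, the product expected per intermediate B: 0.147 in east and 0.196 in north-east.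

On that spare, starting material in east has a half-life of 1.61 h, shorter than 15 h, the intermediates relax with a half-life of 0.462 h, and intermediate B and product relax with one of 0.134 h. So when you come I expect intermediate A, intermediate B and product to stand as 1 to 1.4 to 1.4 times the pull. That puts intermediate B first in east at 48.4%, and intermediate B first in north-east at 41.9%. Please don't top up the coupling partner, because my spare is reckoned from the charge.

The forecast names intermediate B at 49% in east and intermediate B at 42.7% in north-east, slightly above my amounts, holding that “the step 3 equilibrium holds product to just 6–9% of the charge”.

The flasks give intermediate B at 49.0% in east and intermediate B at 42.6% in north-east.

The main reason for the gap between the flasks is the larger charge of protic impurity in north-east: with that difference taken away, north-east reads 49.0% instead of 42.6%. In east the pull stands a little above the product to intermediate B reading of 0.119. In a neighbour of east with 0.077 M of coupling partner, the spare grows to 62.6 mM and the pull to 1.92, above 1, and that flask ends with more product, 44.8%, than intermediate B, 26.4%.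

The numbers of this flask are assumed; what happens was integrated by code.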